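**Retrosynthetic overview**
1. Bryostatin 18 is opened at the C1–O25 lactone and at both hemiketals (rings A and C) to give a seco-acid. C9 and C19 are carried as hindered 1,3-dithianes and all other OH groups as TBS, Piv or NAP ethers.
2. Key late coupling: a Prins cyclization joins the C1–C14 homoallylic alcohol to the C15–C27 enal. This closes ring B 2,6-cis, and the resulting C13 ketone is olefinated to the exocyclic enoate.
3. The C1–C14 piece comes from a C1–C9 dithiane plus (S)-2-allyloxirane (C10–C14). The C15–C27 piece comes from a C17–C19 dithiane plus a C20–C27 epoxide.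
4. C3/C5/C7 and C23/C25 come from iterative Brown allylation and oxidative cleavage starting from neopentyl glycol and (R)-lactate. C11 comes from (S)-epichlorohydrin.
5. Order of ring formation: ring B, then the macrolactone, then rings A and C by hemiketalization on the final desilylation.

Assumptions:
- (−)-Ipc2B(allyl) attacks the Si face of an aldehyde, and (+)-Ipc2B(allyl) the Re face.
- C9 and C19 hemiketalize spontaneously, with the anomeric configuration of the natural product, once their ketones and the C5/C23 OH groups are free.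

---

**Fragment A (C1–C9 dithiane)**

Step 1
Reactants: 1 neopentyl glycol (2,2-dimethylpropane-1,3-diol)
Product: 2 3-[(4-methoxybenzyl)oxy]-2,2-dimethylpropan-1-ol
Conditions: NaH, PMBCl, TBAI (cat.), THF/DMF, 0 °C → rt
Reagents that add atoms: PMBCl, COc1ccc(CCl)cc1
Why: Williamson etherification of the symmetric diol (used in excess) gives mono-protection statistically.

Step 2
Reactants: 2
Product: 3 3-[(4-methoxybenzyl)oxy]-2,2-dimethylpropanal
Conditions: Dess–Martin periodinane, NaHCO3, CH2Cl2, rt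
Reagents that add atoms: none
Why: Mild oxidation gives a non-enolizable aldehyde, so there is no epimerization risk.

Step 3
Reactants: 3
Product: 4 (S)-6-(PMBO)-5,5-dimethylhex-1-en-4-ol (C7 carbinol)
Conditions: (−)-Ipc2B(allyl), Et2O, −78 °C; then NaOH, H2O2
Reagents that add atoms: (−)-B-allyldiisopinocampheylborane (from (+)-α-pinene), C=CCB(C1C(C)C2CC(C1)C2(C)C)C1C(C)C2CC(C1)C2(C)C (stereo omitted)
Why: Brown asymmetric allylboration through a chair transition state with Si-face attack sets C7 (S) by reagent control.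

Step 4
Reactants: 4
Product: 5 C7 pivalate of 4
Conditions: PivCl, pyridine, DMAP (cat.), CH2Cl2, 40 °C
Reagents that add atoms: PivCl, CC(C)(C)C(=O)Cl
Why: Acylation installs the permanent C7 pivalate without touching the stereocentre.

Step 5
Reactants: 5
Product: 6 C5 aldehyde: OHC-CH2-CH(OPiv)-CMe2-CH2OPMB, C7 (S)
Conditions: O3, CH2Cl2, −78 °C (Sudan III end-point); then PPh3
Reagents that add atoms: ozone, [O-][O+]=O
Why: Ozonolysis of the terminal alkene shortens the chain by one carbon to the C5 aldehyde.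

Step 6
Reactants: 6
Product: 7 C5 homoallylic alcohol (C7 OPiv, C5 OH, C3=C2 alkene)
Conditions: (+)-Ipc2B(allyl), Et2O, −78 °C; then NaOH, H2O2
Reagents that add atoms: (+)-B-allyldiisopinocampheylborane, C=CCB(C1C(C)C2CC(C1)C2(C)C)C1C(C)C2CC(C1)C2(C)C
Why: Re-face Brown allylation overrides the β-stereocentre and makes the C5-OH 1,3-anti to C7-O.

Step 7
Reactants: 7
Product: 8 C5-OTBS ether of 7
Conditions: TBSOTf, 2,6-lutidine, CH2Cl2, −78 °C
Reagents that add atoms: TBSOTf, CC(C)(C)[Si](C)(C)OS(=O)(=O)C(F)(F)F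
Why: Silylation protects the C5 alcohol; no stereocentre is touched.

Step 8
Reactants: 8
Product: 9 C3 aldehyde (C7 OPiv, C5 OTBS)
Conditions: O3, CH2Cl2, −78 °C; then PPh3
Reagents that add atoms: ozone, [O-][O+]=O
Why: Alkene cleavage gives the next aldehyde; the β-silyloxy aldehyde has no acidic conditions to eliminate under.

Step 9
Reactants: 9
Product: 10 C3 homoallylic alcohol (C3 OH, C1=C0 alkene)
Conditions: (−)-Ipc2B(allyl), Et2O, −78 °C; then NaOH, H2O2
Reagents that add atoms: (−)-B-allyldiisopinocampheylborane, C=CCB(C1C(C)C2CC(C1)C2(C)C)C1C(C)C2CC(C1)C2(C)C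
Why: Si-face allylboration sets C3 with O anti to the C5-O, giving the 3,5,7 anti,anti triol pattern of the target.

Step 10
Reactants: 10
Product: 11 C3-OTBS ether
Conditions: TBSOTf, 2,6-lutidine, CH2Cl2, −78 °C
Reagents that add atoms: TBSOTf, CC(C)(C)[Si](C)(C)OS(=O)(=O)C(F)(F)F
Why: Silylation protects C3.

Step 11
Reactants: 11
Product: 12 C1 primary alcohol (C1–C9 chain, C9-OPMB)
Conditions: O3, CH2Cl2/MeOH, −78 °C; then NaBH4, 0 °C
Reagents that add atoms: ozone, [O-][O+]=O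
Why: Ozonolysis with reductive work-up converts the terminal vinyl group to CH2OH, which becomes C1.

Step 12
Reactants: 12
Product: 13 C1-OTBS ether
Conditions: TBSCl, imidazole, DMF, rt
Reagents that add atoms: TBSCl, CC(C)(C)[Si](C)(C)Cl
Why: Primary silylation; this TBS is later removed selectively (HF·py) in preference to the hindered secondary TBS groups.

Step 13
Reactants: 13
Product: 14 C9 primary alcohol
Conditions: DDQ, CH2Cl2/pH 7 buffer, 0 °C
Reagents that add atoms: none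
Why: Oxidative removal of PMB; silyl and pivalate esters are inert.

Step 14
Reactants: 14
Product: 15 C9 aldehyde (neopentyl, non-enolizable)
Conditions: Dess–Martin periodinane, NaHCO3, CH2Cl2, rt
Reagents that add atoms: none
Why: Mild oxidation of the primary alcohol.

Step 15
Reactants: 15
Product: 16 A-dithiane: C9 1,3-dithiane; C7 OPiv; C5, C3, C1 OTBS
Conditions: HS(CH2)3SH, Sc(OTf)3 (cat.), CH2Cl2, 0 °C → rt
Reagents that add atoms: propane-1,3-dithiol, SCCCS
Why: Dithioacetalization masks C9 as a ketone equivalent and makes C9 nucleophilic for the next coupling.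

**Fragment B (C10–C14 epoxide)**

Step 16
Reactants: 17 (S)-epichlorohydrin
Product: 18 (S)-1-chloropent-4-en-2-ol
Conditions: CH2=CHMgBr, CuI (10 mol %), THF, −30 °C
Reagents that add atoms: vinylmagnesium bromide, C=C[Mg]Br
Why: Cu-catalysed opening at the terminal epoxide CH2 leaves the stereocentre untouched, so C11 keeps its configuration.

Step 17
Reactants: 18
Product: 19 (S)-2-allyloxirane (C10–C11 epoxide with C12–C14 allyl)
Conditions: NaOH (powdered), Et2O, 0 °C
Reagents that add atoms: none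
Why: Intramolecular Williamson ring closure displaces Cl from C10 with retention at C11 (S).

**Fragment AB (C1–C14)**

Step 18
Reactants: 16 A-dithiane; 19 (S)-2-allyloxirane
Product: 20 AB alcohol: C11-(S)-OH, C9 dithiane, C13=C14 terminal alkene, C1/C3/C5 OTBS, C7 OPiv
Conditions: n-BuLi, THF, −30 → 0 °C; then 19, DMPU, −78 → −20 °C
Reagents that add atoms: none (19 is the reactant)
Why: Corey–Seebach/Smith-type union: the 2-lithiodithiane opens the terminal epoxide carbon (C10), fixing C11 (S) from the epoxide.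

**Fragment C (C15–C27 enal)**

Step 19
Reactants: 3
Product: 21 2-[1-(PMBO)-2-methylpropan-2-yl]-1,3-dithiane (C19 dithiane, C18 gem-dimethyl, C17 OPMB)
Conditions: HS(CH2)3SH, Sc(OTf)3 (cat.), CH2Cl2, 0 °C
Reagents that add atoms: propane-1,3-dithiol, SCCCS
Why: Dithioacetalization of the same neopentyl aldehyde gives the C17–C19 unit.

Step 20
Reactants: 22 methyl (R)-lactate
Product: 23 methyl (R)-2-(TBSO)propanoate
Conditions: TBSCl, imidazole, DMF, rt
Reagents that add atoms: TBSCl, CC(C)(C)[Si](C)(C)Cl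
Why: Silylation protects C26; (R)-lactate supplies C26 (R).

Step 21
Reactants: 23
Product: 24 (R)-2-(TBSO)propanal (C25 aldehyde)
Conditions: DIBAL-H, CH2Cl2, −78 °C
Reagents that add atoms: none
Why: Controlled ester-to-aldehyde reduction; the aldehyde is used without purification because it is volatile.

Step 22
Reactants: 24
Product: 25 C25 homoallylic alcohol (C26 OTBS, C25 OH, C23=C22)
Conditions: (+)-Ipc2B(allyl), Et2O, −78 °C; then NaOH, H2O2
Reagents that add atoms: (+)-B-allyldiisopinocampheylborane, C=CCB(C1C(C)C2CC(C1)C2(C)C)C1C(C)C2CC(C1)C2(C)C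
Why: Re-face allylboration gives the 25,26-syn diol; this is the mismatched pairing with the aldehyde, so the minor isomer is removed by chromatography.

Step 23
Reactants: 25
Product: 26 C25 2-naphthylmethyl (NAP) ether
Conditions: NAP trichloroacetimidate, CSA (cat.), CH2Cl2, rt
Reagents that add atoms: 2-naphthylmethyl trichloroacetimidate, N=C(OCc1ccc2ccccc2c1)C(Cl)(Cl)Cl
Why: An acid-catalysed imidate ether avoids base-induced 1,2-silyl migration; NAP is later removed by DDQ and tolerates the Prins acid.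

Step 24
Reactants: 26
Product: 27 C23 aldehyde
Conditions: OsO4 (cat.), NaIO4, 2,6-lutidine, dioxane/H2O, rt
Reagents that add atoms: sodium periodate (oxygen source), [Na+].[O-]I(=O)(=O)=O
Why: Lemieux–Johnson cleavage is used in place of ozone to spare the naphthalene ring.

Step 25
Reactants: 27
Product: 28 C23 homoallylic alcohol (C21=C20 alkene)
Conditions: (−)-Ipc2B(allyl), Et2O, −78 °C; then NaOH, H2O2
Reagents that add atoms: (−)-B-allyldiisopinocampheylborane, C=CCB(C1C(C)C2CC(C1)C2(C)C)C1C(C)C2CC(C1)C2(C)C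
Why: Si-face allylboration sets C23 as 1,3-anti to C25-O.

Step 26
Reactants: 28
Product: 29 C23-OTBS ether
Conditions: TBSOTf, 2,6-lutidine, CH2Cl2, −78 °C
Reagents that add atoms: TBSOTf, CC(C)(C)[Si](C)(C)OS(=O)(=O)C(F)(F)F
Why: Silylation protects C23.

Step 27
Reactants: 29
Product: 30 C20–C21 terminal epoxide (C21 epimeric mixture)
Conditions: mCPBA, NaHCO3, CH2Cl2, 0 °C
Reagents that add atoms: mCPBA, OOC(=O)c1cccc(Cl)c1
Why: Epoxidation of the monosubstituted alkene; the C21 centre is destroyed again by oxidation in step 29, so its configuration is irrelevant.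

Step 28
Reactants: 21; 30
Product: 31 C21 alcohol (C19 dithiane–C20–C21 linkage made; epimers at C21)
Conditions: n-BuLi, THF, −30 → 0 °C; then 30, DMPU, −78 → −20 °C
Reagents that add atoms: none (30 is the reactant)
Why: The same dithiane–epoxide alkylation attacks the terminal carbon C20.

Step 29
Reactants: 31
Product: 32 C21 ketone
Conditions: Dess–Martin periodinane, NaHCO3, CH2Cl2, rt
Reagents that add atoms: none
Why: Oxidation converges the C21 epimers to one ketone.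

Step 30
Reactants: 32
Product: 33 C21 exocyclic enoate, ester cis to C20 (desired isomer isolated)
Conditions: (MeO)2P(O)CH2CO2Me, NaH, THF, 0 °C → rt; separate E/Z isomers by HPLC
Reagents that add atoms: trimethyl phosphonoacetate, COC(=O)CP(=O)(OC)OC
Why: Horner–Wadsworth–Emmons olefination gives an E/Z mixture (β-silyloxy elimination is kept minor at 0 °C); the isomer with ester cis to C20 is assigned by NOE.

Step 31
Reactants: 33
Product: 34 C17 primary alcohol
Conditions: DDQ, CH2Cl2/pH 7 buffer, 0 °C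
Reagents that add atoms: none
Why: PMB is cleaved faster than NAP under controlled DDQ stoichiometry.

Step 32
Reactants: 34
Product: 35 C17 aldehyde
Conditions: Dess–Martin periodinane, NaHCO3, CH2Cl2, rt
Reagents that add atoms: none
Why: Oxidation to the non-enolizable α-quaternary aldehyde.

Step 33
Reactants: 35
Product: 36 (E)-enal C (C15 aldehyde, C16=C17 E, C19 dithiane, C21 enoate, C23/C26 OTBS, C25 ONAP)
Conditions: Ph3P=CHCHO, toluene, 90 °C
Reagents that add atoms: (formylmethylene)triphenylphosphorane, O=CC=P(c1ccccc1)(c1ccccc1)c1ccccc1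
Why: A stabilized ylide adds C15–C16 with high E-selectivity to give the C16=C17 trans alkene.

**Key coupling and endgame**

Step 34
Reactants: 20 AB alcohol; 36 enal C
Product: 37 ring-B 4-acetoxy-tetrahydropyran (2,6-cis; C11 S, C15 R; C13 epimeric mixture)
Conditions: BF3·OEt2, AcOH, CH2Cl2, −20 → 0 °C
Reagents that add atoms: acetic acid, CC(=O)O
Why: Prins cyclization: the oxocarbenium formed from the C11 alcohol and enal C is attacked by C14, the chair transition state with both substituents equatorial gives 2,6-cis, and acetate traps the C13 cation.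

Step 35
Reactants: 37
Product: 38 C13 alcohol
Conditions: K2CO3, MeOH, 0 °C
Reagents that add atoms: none
Why: Methanolysis of the acetate leaves the hindered pivalate and silyl ethers intact.

Step 36
Reactants: 38
Product: 39 ring-B 4-oxo-tetrahydropyran (C13 ketone)
Conditions: Dess–Martin periodinane, NaHCO3, CH2Cl2, rt
Reagents that add atoms: none
Why: Oxidation removes the transient C13 stereocentre, leaving C11 S and C15 R, 2,6-cis.

Step 37
Reactants: 39
Product: 40 C13 exocyclic enoate, ester cis to C14 (desired isomer)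
Conditions: (MeO)2P(O)CH2CO2Me, NaH, THF, 0 °C; separate isomers by HPLC
Reagents that add atoms: trimethyl phosphonoacetate, COC(=O)CP(=O)(OC)OC
Why: HWE on the near-symmetric ring ketone gives roughly 1:1 E/Z; the natural isomer is isolated and assigned by NOE to the C14 methylene.

Step 38
Reactants: 40
Product: 41 C25 free alcohol
Conditions: DDQ, CH2Cl2/H2O (18:1), rt
Reagents that add atoms: none
Why: Oxidative NAP cleavage; the hindered dithianes, silyl ethers and enoates survive.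

Step 39
Reactants: 41
Product: 42 C1 primary alcohol, C25 alcohol (diol)
Conditions: HF·pyridine, pyridine, THF, 0 °C
Reagents that add atoms: none
Why: Buffered HF cleaves the unhindered primary TBS faster than the secondary TBS ethers.

Step 40
Reactants: 42
Product: 43 seco-acid (C1 CO2H, C25 OH)
Conditions: TEMPO (20 mol %), PhI(OAc)2, MeCN/H2O, rt
Reagents that add atoms: water, O
Why: The TEMPO oxoammonium oxidizes the primary alcohol to the acid and leaves the hindered secondary C25-OH.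

Step 41
Reactants: 43
Product: 44 macrolactone (C1–O25 ester; both dithianes intact)
Conditions: 2,4,6-Cl3C6H2COCl, Et3N, THF; then slow addition to DMAP, toluene, 75 °C (1 mM)
Reagents that add atoms: none (the mixed anhydride leaves)
Why: Yamaguchi macrolactonization under high dilution.

Step 42
Reactants: 44
Product: 45 C9, C19 diketone macrolactone (C3, C5, C23, C26 OTBS)
Conditions: PIFA, CaCO3, MeCN/H2O (9:1), 0 °C
Reagents that add atoms: water, O
Why: Hypervalent-iodine dithioacetal hydrolysis unmasks both ketones under neutral-buffered, non-metal conditions.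

Step 43
Reactants: 45
Product: 46 bryostatin 18
Conditions: HF·pyridine, pyridine, THF, 23 °C, 48 h
Reagents that add atoms: none
Why: Removal of the four TBS groups frees C5-OH and C23-OH, which close onto the C9 and C19 ketones as the ring A and ring C hemiketals with the anomeric configurations of the natural product.

---

**Compound list**

1 | neopentyl glycol | CC(C)(CO)CO | starting material
2 | mono-PMB neopentyl glycol | COc1ccc(COCC(C)(C)CO)cc1 | intermediate
3 | 3-(PMBO)-2,2-dimethylpropanal | COc1ccc(COCC(C)(C)C=O)cc1 | intermediate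
4 | C7 (S) homoallylic alcohol | COc1ccc(COCC(C)(C)[C@@H](O)CC=C)cc1 | intermediate
5 | C7 pivalate | COc1ccc(COCC(C)(C)[C@@H](OC(=O)C(C)(C)C)CC=C)cc1 | intermediate
6 | C5 aldehyde | COc1ccc(COCC(C)(C)[C@@H](OC(=O)C(C)(C)C)CC=O)cc1 | intermediate
7 | C5 alcohol | COc1ccc(COCC(C)(C)[C@@H](OC(=O)C(C)(C)C)C[C@H](O)CC=C)cc1 | intermediate
8 | C5-OTBS | COc1ccc(COCC(C)(C)[C@@H](OC(=O)C(C)(C)C)C[C@H](O[Si](C)(C)C(C)(C)C)CC=C)cc1 | intermediate
9 | C3 aldehyde | COc1ccc(COCC(C)(C)[C@@H](OC(=O)C(C)(C)C)C[C@H](O[Si](C)(C)C(C)(C)C)CC=O)cc1 | intermediate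
10 | C3 alcohol | COc1ccc(COCC(C)(C)[C@@H](OC(=O)C(C)(C)C)C[C@H](O[Si](C)(C)C(C)(C)C)C[C@@H](O)CC=C)cc1 | intermediate
11 | C3-OTBS | COc1ccc(COCC(C)(C)[C@@H](OC(=O)C(C)(C)C)C[C@H](O[Si](C)(C)C(C)(C)C)C[C@@H](O[Si](C)(C)C(C)(C)C)CC=C)cc1 | intermediate
12 | C1 alcohol | COc1ccc(COCC(C)(C)[C@@H](OC(=O)C(C)(C)C)C[C@H](O[Si](C)(C)C(C)(C)C)C[C@@H](O[Si](C)(C)C(C)(C)C)CCO)cc1 | intermediate
13 | C1-OTBS | COc1ccc(COCC(C)(C)[C@@H](OC(=O)C(C)(C)C)C[C@H](O[Si](C)(C)C(C)(C)C)C[C@@H](O[Si](C)(C)C(C)(C)C)CCO[Si](C)(C)C(C)(C)C)cc1 | intermediate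
14 | C9 alcohol | OCC(C)(C)[C@@H](OC(=O)C(C)(C)C)C[C@H](O[Si](C)(C)C(C)(C)C)C[C@@H](O[Si](C)(C)C(C)(C)C)CCO[Si](C)(C)C(C)(C)C | intermediate
15 | C9 aldehyde | O=CC(C)(C)[C@@H](OC(=O)C(C)(C)C)C[C@H](O[Si](C)(C)C(C)(C)C)C[C@@H](O[Si](C)(C)C(C)(C)C)CCO[Si](C)(C)C(C)(C)C | intermediate
16 | A-dithiane | C1CSC(SC1)C(C)(C)[C@@H](OC(=O)C(C)(C)C)C[C@H](O[Si](C)(C)C(C)(C)C)C[C@@H](O[Si](C)(C)C(C)(C)C)CCO[Si](C)(C)C(C)(C)C | intermediate
17 | (S)-epichlorohydrin | ClC[C@@H]1CO1 | starting material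
18 | (S)-1-chloropent-4-en-2-ol | C=CC[C@H](O)CCl | intermediate
19 | (S)-2-allyloxirane | C=CC[C@H]1CO1 | intermediate
20 | AB alcohol | C=CC[C@H](O)CC1(SCCCS1)C(C)(C)[C@@H](OC(=O)C(C)(C)C)C[C@H](O[Si](C)(C)C(C)(C)C)C[C@@H](O[Si](C)(C)C(C)(C)C)CCO[Si](C)(C)C(C)(C)C | intermediate
21 | C17–C19 dithiane | COc1ccc(COCC(C)(C)C2SCCCS2)cc1 | intermediate
22 | methyl (R)-lactate | C[C@@H](O)C(=O)OC | starting material
23 | TBS lactate | C[C@@H](O[Si](C)(C)C(C)(C)C)C(=O)OC | intermediate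
24 | TBS lactaldehyde | C[C@@H](O[Si](C)(C)C(C)(C)C)C=O | intermediate
25 | C25 alcohol | C[C@@H](O[Si](C)(C)C(C)(C)C)[C@H](O)CC=C | intermediate
26 | C25 NAP ether | C[C@@H](O[Si](C)(C)C(C)(C)C)[C@H](OCc1ccc2ccccc2c1)CC=C | intermediate
27 | C23 aldehyde | C[C@@H](O[Si](C)(C)C(C)(C)C)[C@H](OCc1ccc2ccccc2c1)CC=O | intermediate
28 | C23 alcohol | C[C@@H](O[Si](C)(C)C(C)(C)C)[C@H](OCc1ccc2ccccc2c1)C[C@@H](O)CC=C | intermediate
29 | C23-OTBS alkene | C[C@@H](O[Si](C)(C)C(C)(C)C)[C@H](OCc1ccc2ccccc2c1)C[C@@H](O[Si](C)(C)C(C)(C)C)CC=C | intermediate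
30 | epoxide (C21 mixture) | C[C@@H](O[Si](C)(C)C(C)(C)C)[C@H](OCc1ccc2ccccc2c1)C[C@@H](O[Si](C)(C)C(C)(C)C)CC1CO1 | intermediate
31 | C21 alcohol | COc1ccc(COCC(C)(C)C2(CC(O)C[C@H](O[Si](C)(C)C(C)(C)C)C[C@@H](OCc3ccc4ccccc4c3)[C@@H](C)O[Si](C)(C)C(C)(C)C)SCCCS2)cc1 | intermediate
32 | C21 ketone | COc1ccc(COCC(C)(C)C2(CC(=O)C[C@H](O[Si](C)(C)C(C)(C)C)C[C@@H](OCc3ccc4ccccc4c3)[C@@H](C)O[Si](C)(C)C(C)(C)C)SCCCS2)cc1 | intermediate
33 | C21 enoate | COc1ccc(COCC(C)(C)C2(C/C(=C\C(=O)OC)C[C@H](O[Si](C)(C)C(C)(C)C)C[C@@H](OCc3ccc4ccccc4c3)[C@@H](C)O[Si](C)(C)C(C)(C)C)SCCCS2)cc1 | intermediate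
34 | C17 alcohol | OCC(C)(C)C1(C/C(=C\C(=O)OC)C[C@H](O[Si](C)(C)C(C)(C)C)C[C@@H](OCc2ccc3ccccc3c2)[C@@H](C)O[Si](C)(C)C(C)(C)C)SCCCS1 | intermediate
35 | C17 aldehyde | O=CC(C)(C)C1(C/C(=C\C(=O)OC)C[C@H](O[Si](C)(C)C(C)(C)C)C[C@@H](OCc2ccc3ccccc3c2)[C@@H](C)O[Si](C)(C)C(C)(C)C)SCCCS1 | intermediate
36 | enal C | O=C/C=C/C(C)(C)C1(C/C(=C\C(=O)OC)C[C@H](O[Si](C)(C)C(C)(C)C)C[C@@H](OCc2ccc3ccccc3c2)[C@@H](C)O[Si](C)(C)C(C)(C)C)SCCCS1 | intermediate
37 | Prins product (C13 OAc, epimeric) | CC(=O)OC1C[C@@H](CC2(SCCCS2)C(C)(C)[C@@H](OC(=O)C(C)(C)C)C[C@H](O[Si](C)(C)C(C)(C)C)C[C@@H](O[Si](C)(C)C(C)(C)C)CCO[Si](C)(C)C(C)(C)C)O[C@@H](/C=C/C(C)(C)C3(C/C(=C\C(=O)OC)C[C@H](O[Si](C)(C)C(C)(C)C)C[C@@H](OCc4ccc5ccccc5c4)[C@@H](C)O[Si](C)(C)C(C)(C)C)SCCCS3)C1 | intermediate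
38 | C13 alcohol | OC1C[C@@H](CC2(SCCCS2)C(C)(C)[C@@H](OC(=O)C(C)(C)C)C[C@H](O[Si](C)(C)C(C)(C)C)C[C@@H](O[Si](C)(C)C(C)(C)C)CCO[Si](C)(C)C(C)(C)C)O[C@@H](/C=C/C(C)(C)C3(C/C(=C\C(=O)OC)C[C@H](O[Si](C)(C)C(C)(C)C)C[C@@H](OCc4ccc5ccccc5c4)[C@@H](C)O[Si](C)(C)C(C)(C)C)SCCCS3)C1 | intermediate
39 | ring-B ketone | O=C1C[C@@H](CC2(SCCCS2)C(C)(C)[C@@H](OC(=O)C(C)(C)C)C[C@H](O[Si](C)(C)C(C)(C)C)C[C@@H](O[Si](C)(C)C(C)(C)C)CCO[Si](C)(C)C(C)(C)C)O[C@@H](/C=C/C(C)(C)C3(C/C(=C\C(=O)OC)C[C@H](O[Si](C)(C)C(C)(C)C)C[C@@H](OCc4ccc5ccccc5c4)[C@@H](C)O[Si](C)(C)C(C)(C)C)SCCCS3)C1 | intermediate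
40 | C13 enoate | COC(=O)/C=C1/C[C@@H](CC2(SCCCS2)C(C)(C)[C@@H](OC(=O)C(C)(C)C)C[C@H](O[Si](C)(C)C(C)(C)C)C[C@@H](O[Si](C)(C)C(C)(C)C)CCO[Si](C)(C)C(C)(C)C)O[C@@H](/C=C/C(C)(C)C3(C/C(=C\C(=O)OC)C[C@H](O[Si](C)(C)C(C)(C)C)C[C@@H](OCc4ccc5ccccc5c4)[C@@H](C)O[Si](C)(C)C(C)(C)C)SCCCS3)C1 | intermediate
41 | C25 alcohol | COC(=O)/C=C1/C[C@@H](CC2(SCCCS2)C(C)(C)[C@@H](OC(=O)C(C)(C)C)C[C@H](O[Si](C)(C)C(C)(C)C)C[C@@H](O[Si](C)(C)C(C)(C)C)CCO[Si](C)(C)C(C)(C)C)O[C@@H](/C=C/C(C)(C)C3(C/C(=C\C(=O)OC)C[C@H](O[Si](C)(C)C(C)(C)C)C[C@@H](O)[C@@H](C)O[Si](C)(C)C(C)(C)C)SCCCS3)C1 | intermediate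
42 | C1/C25 diol | COC(=O)/C=C1/C[C@@H](CC2(SCCCS2)C(C)(C)[C@@H](OC(=O)C(C)(C)C)C[C@H](O[Si](C)(C)C(C)(C)C)C[C@@H](O[Si](C)(C)C(C)(C)C)CCO)O[C@@H](/C=C/C(C)(C)C3(C/C(=C\C(=O)OC)C[C@H](O[Si](C)(C)C(C)(C)C)C[C@@H](O)[C@@H](C)O[Si](C)(C)C(C)(C)C)SCCCS3)C1 | intermediate
43 | seco-acid | COC(=O)/C=C1/C[C@@H](CC2(SCCCS2)C(C)(C)[C@@H](OC(=O)C(C)(C)C)C[C@H](O[Si](C)(C)C(C)(C)C)C[C@@H](O[Si](C)(C)C(C)(C)C)CC(=O)O)O[C@@H](/C=C/C(C)(C)C3(C/C(=C\C(=O)OC)C[C@H](O[Si](C)(C)C(C)(C)C)C[C@@H](O)[C@@H](C)O[Si](C)(C)C(C)(C)C)SCCCS3)C1 | intermediate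
44 | bis-dithiane macrolactone | O=C1C[C@H](O[Si](C)(C)C(C)(C)C)C[C@@H](O[Si](C)(C)C(C)(C)C)C[C@H](OC(=O)C(C)(C)C)C(C)(C)C2(SCCCS2)C[C@@H]3C/C(=C/C(=O)OC)C[C@@H](O3)/C=C/C(C)(C)C4(SCCCS4)C/C(=C\C(=O)OC)C[C@H](O[Si](C)(C)C(C)(C)C)C[C@@H](O1)[C@@H](C)O[Si](C)(C)C(C)(C)C | intermediate
45 | diketone macrolactone | O=C1C[C@H](O[Si](C)(C)C(C)(C)C)C[C@@H](O[Si](C)(C)C(C)(C)C)C[C@H](OC(=O)C(C)(C)C)C(C)(C)C(=O)C[C@@H]2C/C(=C/C(=O)OC)C[C@@H](O2)/C=C/C(C)(C)C(=O)C/C(=C\C(=O)OC)C[C@H](O[Si](C)(C)C(C)(C)C)C[C@@H](O1)[C@@H](C)O[Si](C)(C)C(C)(C)C | intermediate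
46 | bryostatin 18 | COC(=O)/C=C1/C[C@H]2C[C@]3(O)O[C@H](C[C@@H](O)CC(=O)O[C@@H]([C@@H](C)O)C[C@@H]4C/C(=C/C(=O)OC)C[C@@](O)(O4)C(C)(C)/C=C/[C@@H](C1)O2)C[C@H](OC(=O)C(C)(C)C)C3(C)C | target

---

**Totals**
- Total step count: 43.
- Longest linear sequence: 26 steps (1–15, 18, then 34–43).

**Three steps most likely to fail**
1. **Step 34 (Prins).** Risks are TBS or NAP loss under BF3/AcOH, 2-oxonia-Cope scrambling, and loss of cis selectivity.
   - Fallback: build ring B by a base-mediated route instead. Use the ethylene-ketal analogue of epoxide 19 (from methyl acetoacetate) in step 18. Hydrolyse it to the methyl ketone and do a lithium-enolate aldol with enal 36. Dehydrate to the dienone, then close ring B by DBU-promoted 6-endo oxa-Michael addition to give ketone 39.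
2. **Step 18 (and the same lithiation in step 28).** Lithiating a 2-tert-alkyl dithiane and opening a terminal epoxide with it is sterically very demanding, and the anion could attack the C7 pivalate.
   - Fallback: form C9–C10 by aldol chemistry. Convert aldehyde 15 to its methyl ketone (MeMgBr, then DMP) and do a boron aldol (Cy2BCl, Et3N) with but-3-enal. This gives the C9-ketone analogue of 20. C9 would then be masked by closing ring A as its C5-O methyl ketal.
3. **Step 37 (C13 ketone olefination).** The ring ketone is almost symmetric, so the HWE gives poor E/Z control, and base can cause retro-oxa-Michael ring opening.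
   - Fallback: fix the enoate geometry before ring closure. Run a pyran annulation in which the allylsilane partner already carries the exocyclic enoate, so ring B forms directly from the enal with the enoate geometry set.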